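The synthesis rests on reading the central 2,3-diarylbuta-1,3-diene C2=Calpha(Ar)–Calpha'(Ar)=C2' as a former hexa-2,4-diyne. On each exocyclic alkene the furanone oxygen O1 stands trans to catechol ring B. That is the signature of an anti addition of O1 (to C2) and aryl (to Calpha) across a triple bond. The key step treats an open-chain 1,6-bis(2-hydroxyaryl)hexa-2,4-diyne-1,6-diol with two equivalents of a protected 4-iodocatechol under zerovalent palladium. In one flask it closes both five-membered oxygen rings, attaches both rings B and fixes both alkene geometries. Oxidation of the two carbinols and removal of six acetal groups then complete the target.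

Key step: step 6

Assumption: the alkene geometry is taken exactly as written in the SMILES (O1 cis to the other diene half and trans to ring B on both alkenes, 2Z,2'Z by the CIP rules), and atoms carry aurone numbering (O1, C2, C3 in the furanone, Calpha exocyclic).

Step 1
Reactants: 1 2,4-dihydroxybenzaldehyde
Product: 2 2-hydroxy-4-(methoxymethoxy)benzaldehyde
Conditions: MOMCl (1.1 equiv), K2CO3 (1.5 equiv), acetone, 0 °C → rt
Reagents that add atoms: chloromethyl methyl ether (MOMCl), COCCl
Why: Williamson-type O-alkylation under weak base, in which the 2-OH is locked in a hydrogen bond to the formyl oxygen and is the less acidic and less nucleophilic phenol, so a slight excess of MOMCl should react only at the 4-OH.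

Step 2
Reactants: 2 2-hydroxy-4-(methoxymethoxy)benzaldehyde; 3 ethynylmagnesium bromide
Product: 4 rac-1-[2-hydroxy-4-(methoxymethoxy)phenyl]prop-2-yn-1-ol
Conditions: 3 (3 equiv, 0.5 M in THF), THF, 0 °C → rt; sat. aq. NH4Cl, 0 °C; Et3N-deactivated silica
Reagents that add atoms: ethynylmagnesium bromide (3), C#C[Mg]Br
Why: Alkynyl Grignard 1,2-addition to an aldehyde, in which the first equivalent merely turns the phenol into its magnesium phenoxide, further reagent adds to the formyl group, and the new carbinol centre arises racemic, which is harmless because step 7 erases it.

Step 3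
Reactants: 4 rac-1-[2-hydroxy-4-(methoxymethoxy)phenyl]prop-2-yn-1-ol (two molecules)
Product: 5 1,6-bis[2-hydroxy-4-(methoxymethoxy)phenyl]hexa-2,4-diyne-1,6-diol (rac and meso forms together)
Conditions: Cu(OAc)2 (3 equiv), pyridine/MeCN, rt → 40 °C, argon
Reagents that add atoms: none
Why: Eglinton coupling, in which the copper acetylide is dimerized by divalent copper in pyridine to forge the future Calpha–Calpha' bond; the medium contains no palladium, no O2 and no alkylating oxidant, because ortho-phenols of this type can be cyclized prematurely by divalent palladium, oxidized by copper under O2 and O-alkylated by haloester oxidants, and the two carbinol centres simply combine to a diastereomer mixture of no consequence.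

Step 4
Reactants: 6 catechol
Product: 7 1,2-bis(methoxymethoxy)benzene
Conditions: NaH (2.5 equiv), MOMCl (2.5 equiv), THF/DMF, 0 °C → rt, argon
Reagents that add atoms: chloromethyl methyl ether (MOMCl), COCCl
Why: Double Williamson-type O-alkylation of the sodium catecholate with the reactive alpha-chloro ether, run under inert gas so that the catecholate is not oxidized.

Step 5
Reactants: 7 1,2-bis(methoxymethoxy)benzene
Product: 8 4-iodo-1,2-bis(methoxymethoxy)benzene
Conditions: NIS (1.05 equiv), MeCN, rt → 50 °C, dark
Reagents that add atoms: N-iodosuccinimide (NIS), O=C1CCC(=O)N1I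
Why: Electrophilic aromatic iodination in a polar, acid-free medium, in which both acetal oxygens activate the ring, attack para to one of them (C4) is preferred over the crowded positions C3 and C6, and the absence of added acid spares the MOM groups.

Step 6
Reactants: 5 1,6-bis[2-hydroxy-4-(methoxymethoxy)phenyl]hexa-2,4-diyne-1,6-diol; 8 4-iodo-1,2-bis(methoxymethoxy)benzene (2.4 equiv)
Product: 10 hexa-MOM bis-carbinol (2Z,2'Z)-2,2'-{1,2-bis[3,4-bis(methoxymethoxy)phenyl]ethane-1,2-diylidene}bis[6-(methoxymethoxy)-2,3-dihydrobenzofuran-3-ol] (carbinol centres unselected), via mono-oxyarylated enyne 9 (not isolated)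
Conditions: Pd(PPh3)4 (10 mol %), K2CO3 (5 equiv), degassed MeCN, 50 °C, slow addition of 5 to the premixed catalyst and 8, argon, dark; filtration through basic alumina, crude 10 used at once (no silica, no acid)
Reagents that add atoms: none
Why: Proposed new method: oxidative addition of 8 to zerovalent palladium gives an arylpalladium iodide (divalent palladium) that coordinates one triple bond of 5, the potassium phenoxide attacks the carbinol-bearing alkyne carbon C2 from the face opposite the metal, and the resulting alkenyl(aryl)palladium collapses by reductive elimination to the Calpha–aryl bond, after which enyne 9 passes through the same cycle at its remaining triple bond. The closest known reaction type is the Cacchi-type oxypalladation–reductive elimination of alkynes carrying a tethered oxygen nucleophile with aryl halides, which gives stereodefined arylidene oxacycles, taken together with the 5-exo cyclization of 2-(1-hydroxyprop-2-ynyl)phenols used for aurones; the conjugated 1,3-diyne substrate and the twofold run are what is new. Both dihydrofuran rings close in the 5-exo-dig mode (O1–C2 and O1'–C2'). No sp3 centre is created, and each tetrasubstituted alkene geometry is dictated by the anti relationship between oxygen attack and palladium followed by reductive elimination with retention, so ring B ends up trans to O1 and cis to C3. The step needs 5-exo closure to beat 6-endo closure, and anti-oxypalladation to beat syn-carbopalladation and closure without aryl transfer: the short ortho-phenoxide tether, the sp3 carbinol at C3 (no ynone Michael bias toward a chromone) and the habit of 1,3-diynes to accept nucleophiles at their terminal carbon direct oxygen to C2 and palladium to Calpha, while a fully formed phenoxide, a polar solvent and an excess of preformed arylpalladium iodide at moderate temperature favour the outer-sphere pathway. The second closure is the harder one because the new enol ether feeds electron density into the remaining alkyne and Calpha is already crowded, but in 9 the C3 carbinol lies trans to the alkynyl group and so cannot divert the enyne into a furan.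

Step 7
Reactants: 10 hexa-MOM bis-carbinol
Product: 11 (2Z,2'Z)-2,2'-{1,2-bis[3,4-bis(methoxymethoxy)phenyl]ethane-1,2-diylidene}bis[6-(methoxymethoxy)benzofuran-3(2H)-one]
Conditions: activated MnO2 (large excess), solid NaHCO3, CH2Cl2, rt, dark; filtration through Celite
Reagents that add atoms: none
Why: Heterogeneous MnO2 oxidation of allylic and benzylic alcohols, the standard passage from 2-alkylidene-2,3-dihydrobenzofuran-3-ols to aurones, whose neutral buffered medium avoids ionization of the C3–OH bond toward aromatic benzofurans, removes both unselected carbinol centres and leaves the two alkene geometries untouched.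

Step 8
Reactants: 11 hexa-MOM derivative of the target
Product: 12 target
Conditions: HCl (1.25 M in MeOH), THF, 0 °C → rt, argon, dark
Reagents that add atoms: none
Why: Acid-catalysed transacetalization of aryl MOM ethers with methanol releases all six phenols, the vinylogous ester core of an aurone being stable to such acid, while low temperature, darkness and exclusion of air are meant to suppress E/Z isomerization of the push-pull alkenes and oxidation of the catechols.

Compound list
1 | 2,4-dihydroxybenzaldehyde | O=Cc1ccc(O)cc1O | starting material
2 | 2-hydroxy-4-(methoxymethoxy)benzaldehyde | O=Cc1ccc(OCOC)cc1O | intermediate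
3 | ethynylmagnesium bromide | C#C[Mg]Br | starting material
4 | rac-1-[2-hydroxy-4-(methoxymethoxy)phenyl]prop-2-yn-1-ol | C#CC(O)c1ccc(OCOC)cc1O | intermediate
5 | 1,6-bis[2-hydroxy-4-(methoxymethoxy)phenyl]hexa-2,4-diyne-1,6-diol, rac and meso forms together | OC(C#CC#CC(O)c1ccc(OCOC)cc1O)c1ccc(OCOC)cc1O | intermediate
6 | catechol (benzene-1,2-diol) | Oc1ccccc1O | starting material
7 | 1,2-bis(methoxymethoxy)benzene | COCOc1ccccc1OCOC | intermediate
8 | 4-iodo-1,2-bis(methoxymethoxy)benzene | COCOc1ccc(I)cc1OCOC | intermediate
9 | mono-oxyarylated enyne, (Z)-2-{1-[3,4-bis(methoxymethoxy)phenyl]-4-hydroxy-4-[2-hydroxy-4-(methoxymethoxy)phenyl]but-2-yn-1-ylidene}-6-(methoxymethoxy)-2,3-dihydrobenzofuran-3-ol; O1 cis to the alkynyl group, ring B trans to O1; carbinol centres unselected; formed and consumed in the flask of step 6 | OC1/C(=C(/C#CC(O)c2ccc(OCOC)cc2O)c2ccc(OCOC)c(OCOC)c2)Oc2cc(OCOC)ccc21 | intermediate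
10 | hexa-MOM bis-carbinol, (2Z,2'Z)-2,2'-{1,2-bis[3,4-bis(methoxymethoxy)phenyl]ethane-1,2-diylidene}bis[6-(methoxymethoxy)-2,3-dihydrobenzofuran-3-ol]; on each alkene O1 cis to the other diene half, ring B trans to O1 and cis to C3; carbinol centres unselected | OC1/C(=C(/C(=C2\Oc3cc(OCOC)ccc3C2O)c2ccc(OCOC)c(OCOC)c2)c2ccc(OCOC)c(OCOC)c2)Oc2cc(OCOC)ccc21 | intermediate
11 | (2Z,2'Z)-2,2'-{1,2-bis[3,4-bis(methoxymethoxy)phenyl]ethane-1,2-diylidene}bis[6-(methoxymethoxy)benzofuran-3(2H)-one] | O=C1/C(=C(/C(=C2\Oc3cc(OCOC)ccc3C2=O)c2ccc(OCOC)c(OCOC)c2)c2ccc(OCOC)c(OCOC)c2)Oc2cc(OCOC)ccc21 | intermediate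
12 | (2Z,2'Z)-2,2'-[1,2-bis(3,4-dihydroxyphenyl)ethane-1,2-diylidene]bis[6-hydroxybenzofuran-3(2H)-one] | O=C1/C(=C(/C(=C2\Oc3cc(O)ccc3C2=O)c2ccc(O)c(O)c2)c2ccc(O)c(O)c2)Oc2cc(O)ccc21 | target

Total step count: 8
Longest linear sequence: 6 steps (1 → 2 → 4 → 5 → 10 → 11 → 12, that is steps 1, 2, 3, 6, 7, 8)

Steps most likely to fail

First, step 6.
- **What may go wrong:** closure in the 6-endo sense, syn-carbopalladation of a triple bond by the arylpalladium species, ring closure without aryl transfer through protonation of the alkenylpalladium, or stalling after the first cycle because the second alkyne is deactivated and crowded.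
- **Fallback:** it uses known reaction types only and splits the cascade into an anti iodoetherification and a cross-coupling. It sets out from 5 and from 8. Treating 5 with I2 and NaHCO3 in MeCN at 0 °C should bring about a twofold 5-exo electrophilic iodocyclization, in which O1 and iodine add anti, to give the (E,E)-diiodo diene diol F1. In parallel, Miyaura borylation of 8 (B2pin2, PdCl2(dppf), KOAc, dioxane, 80 °C) gives the aryl pinacol boronate F2. A double Suzuki–Miyaura coupling of F1 with F2 (Pd(PPh3)4, K3PO4, THF/H2O, 50 °C) exchanges each iodine for ring B with retention of alkene geometry and comes back to the route at 10.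

Second, step 8.
- **What may go wrong:** acid-promoted rotation about the C2=Calpha bonds through the protonated vinylogous ester, whose positive charge is shared with the para oxygen of ring B. Incomplete cleavage of the six acetals at a temperature low enough to hold the geometry is also possible, as is aerial oxidation of the liberated catechols.
- **Fallback:** it replaces acid solvolysis by an exchange of protecting groups in a non-acidic medium. It sets out from 11. TMSOTf and 2,2'-bipyridyl in MeCN at 0 °C convert the aryl acetals into silyl ethers and give the hexakis(trimethylsilyl) ether F4. This ether is hydrolysed by water at neutral pH during work-up, which comes back to the route at 12.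

Third, step 7.
- **What may go wrong:** ionization of the doubly activated C3–OH bonds with allylic transposition and aromatization before oxidation is complete, or sluggish oxidation because ring B lies cis to C3 and shields the carbinol.
- **Fallback:** it moves the oxidation ahead of the introduction of ring B, so that the carbinol being oxidized is neither shielded nor activated by an electron-rich aryl group at Calpha. It sets out from 5. The iodocyclization described above gives F1, and MnO2 in CH2Cl2 oxidizes it to the (E,E)-diiodo diene dione F3. A double Suzuki–Miyaura coupling of F3 with F2 (Pd(PPh3)4, K3PO4, THF/H2O, rt → 40 °C), with retention at the beta-iodo enone carbons, comes back to the route at 11 and bypasses 10 altogether.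

Further compounds
F1 | step 6 | (E,E)-diiodo diene diol, 2,2'-(1,2-diiodoethane-1,2-diylidene)bis[6-(methoxymethoxy)-2,3-dihydrobenzofuran-3-ol], iodine trans to O1 on each alkene, carbinol centres unselected | OC1/C(=C(/C(=C2\Oc3cc(OCOC)ccc3C2O)I)I)Oc2cc(OCOC)ccc21
F2 | step 6 | 2-[3,4-bis(methoxymethoxy)phenyl]-4,4,5,5-tetramethyl-1,3,2-dioxaborolane | COCOc1ccc(B2OC(C)(C)C(C)(C)O2)cc1OCOC
F3 | step 7 | (E,E)-diiodo diene dione, 2,2'-(1,2-diiodoethane-1,2-diylidene)bis[6-(methoxymethoxy)benzofuran-3(2H)-one], iodine trans to O1 on each alkene | O=C1/C(=C(/C(=C2\Oc3cc(OCOC)ccc3C2=O)I)I)Oc2cc(OCOC)ccc21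
F4 | step 8 | hexakis(trimethylsilyl) ether of the target, alkene geometry as in 11 | O=C1/C(=C(/C(=C2\Oc3cc(O[Si](C)(C)C)ccc3C2=O)c2ccc(O[Si](C)(C)C)c(O[Si](C)(C)C)c2)c2ccc(O[Si](C)(C)C)c(O[Si](C)(C)C)c2)Oc2cc(O[Si](C)(C)C)ccc21
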